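Double product climbed slowly in the summer flask, the flask asked about: 16.7% after 90.0 min, with half of the feed of substrate in.

| flask | substrate | reagent | capture agent | remark | time |
|---|---|---|---|---|---|
| summer | 0.015 M (fed, over 3.0 h) | 0.030 M | 0.30 mM | the very flask that is asked about, followed so far; the fed solution adds 0.25 times the starting volume |  |
| midnight | 0.0075 M (fed, over 3.0 h) | 0.030 M | 0.30 mM | run made earlier; the fed solution adds 0.25 times the starting volume |  |
| flask | 0.015 M (fed, over 3.0 h) | 0.0300 M | 0.300 mM | the fed solution adds 0.25 times the starting volume | 8.0 h |

summer run (percent of the substrate charged): time / min: double product / % = 60.0: 9.2; 80.0: 14.8; 90.0: 16.7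

midnight run (percent of the substrate charged): time / h: double product / % = 1.00: 9.9; 2.00: 26.7; 3.00: 39.3; 6.00: 39.4

(readings scatter by 0.3 percentage points)

- the moment within 8.0 h at which there is most double product
- the amount of double product, in percent of the substrate charged, at that time
- earliest time at which at least nineteen twentieths of that best amount are there
- latest time at which they still are

Double product takes two reagent per substrate, so for the summer flask I reckoned a cover c of 1.00, c being the reagent charged over 2 times the substrate charged. That flask sat at the crossing, where neither charge is the limiting reagent on paper, while midnight had a cover of 2.00, twice that of the summer flask.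

I bracketed the top from both sides. From above, the summer flask trailed midnight at the shared hour, 9.2% against 9.9%, a ratio of 0.929, and I expected that lag to grow. I read midnight's 39.3% and 39.4% as two sides of a hump. A parabola leaving the earlier reading at the previous hour's climb of 13 percentage points tops out at 48.7%, so my ceiling for the summer flask was 45.3%. From below, I let the summer flask gain, up to the end of the feed, what midnight gained over that stretch, reading midnight halfway between its first two points, scaled by the ratio of the covers. That floor was 27.2%.

The forecast gave 44% at 8 h, open from 5 h to 8 h, on the ground that “everything slows and over-reaction can't destroy much product”. Its height stood inside my bracket, just under the ceiling.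

The flask gave 35.3% at 4.13 h, inside the bracket and earlier than the forecast's time, open from 3.25 h to 5.59 h.

    substrate + reagent → mono adduct + by-product (k = 80.7 M⁻¹ h⁻¹)
    reagent + mono adduct → double product + by-product (k = 105 M⁻¹ h⁻¹)
    mono adduct + capture agent → trapped intermediate (k = 10.3 M⁻¹ h⁻¹)
    mono adduct → side product (k = 0.331 h⁻¹)
    double product ⇌ isomer of the product (K = 1.62, k = 0.394 h⁻¹)

In the flask, reagent took mono adduct 4.9 times as fast as the path to side product at 2.08 h. By 8.00 h that ratio was 1.2, with 15% of the reagent left. The neighbour flask with 0.037 M of substrate had a cover of 0.405; its reagent ran out, at 0.00693% of the charge, with 46.8% of its substrate unused, and its best was 16.9%.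

(Readings and results come from a simulation with made-up constants; scatter was added.)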